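**Plan**
- Feature: the benzene ring is 1,3,5-substituted, with the (S)-2-hydroxytetradecyl chain on C1, an acetoxy group on C3, a free hydroxyl on C5 and C–H at C2, C4 and C6. The two oxygens are meta to each other and to the chain, so one can enter as a ketene carbonyl and the other as an ynol ether oxygen.
- Retrosynthesis: remove the acetyl and two silyl groups, then cut ring bonds C2–C3, C4–C5 and C5–C6 to a 3-alkylcyclobutenone and (triisopropylsilyloxy)acetylene. The cyclobutenone is cut to a terminal alkyne and dichloroketene, and the alkyne at its propargylic C–C bond to an epoxide and acetylide.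
- Forward: the C16 chain is joined first, the four-membered ring is built on its alkyne, and the benzene ring arises last in one step, already carrying one free and one silylated oxygen.
- Stereochemistry: the only stereocenter comes from hydrolytic kinetic resolution of racemic 1,2-epoxytetradecane and is not touched afterwards.

Key step: step 7

Assumption: with a simple 1,2-epoxyalkane the (S,S) enantiomer of (salen)Co(OAc) consumes the (R)-epoxide and leaves the (S)-epoxide; the sign of rotation of recovered 2 is to be checked before going on. Here salen is the dianion of N,N′-bis(3,5-di-tert-butylsalicylidene)-1,2-cyclohexanediamine and the complex contains trivalent cobalt.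

**Route**

Step 1
Reactants: 1 racemic 1,2-epoxytetradecane (2-dodecyloxirane)
Product: 2 (S)-1,2-epoxytetradecane
Conditions: (S,S)-(salen)Co(OAc) (0.5 mol %), H2O (0.55 equiv), minimal THF, 0 °C → rt; distillation from the diol
Reagents that add atoms: none
Why: Jacobsen hydrolytic kinetic resolution, in which the chiral cobalt salen complex opens the (R)-epoxide with water much faster than the (S)-epoxide, so that running slightly past half conversion should leave 2 in high enantiomeric purity and thereby fix the target's only stereocenter.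

Step 2
Reactants: 2 (S)-1,2-epoxytetradecane; 3 lithium acetylide–ethylenediamine complex
Product: 4 (S)-hexadec-1-yn-4-ol
Conditions: LiC≡CH·H2NCH2CH2NH2 (1.5 equiv), DMSO, 0 °C → rt; then H2O
Reagents that add atoms: none
Why: SN2 opening of a terminal epoxide by an acetylide occurs at the unhindered CH2, so the propargylic C–C bond forms while the carbinol carbon is not involved and keeps its (S) configuration.

Step 3
Reactants: 4 (S)-hexadec-1-yn-4-ol
Product: 5 (S)-tert-butyl(hexadec-1-yn-4-yloxy)dimethylsilane
Conditions: TBSCl, imidazole, DMF, rt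
Reagents that add atoms: tert-butyldimethylsilyl chloride, CC(C)(C)[Si](C)(C)Cl
Why: Imidazole-promoted silylation of a secondary alcohol gives an ether that should survive zinc salts, hot toluene and acylation and can be removed by fluoride at the end.

Step 4
Reactants: 5 (S)-tert-butyl(hexadec-1-yn-4-yloxy)dimethylsilane; 6 trichloroacetyl chloride
Product: 8 (S)-3-[2-(tert-butyldimethylsilyloxy)tetradecyl]-4,4-dichlorocyclobut-2-en-1-one, via dichloroketene 7 (not isolated)
Conditions: Cl3CCOCl (2 equiv, slow addition), Zn(Cu) couple, Et2O/DME, rt → 35 °C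
Reagents that add atoms: none
Why: Ketene–alkyne [2+2] cycloaddition with dichloroketene made by zinc dechlorination of 6, in which the terminal alkyne carbon bonds to the ketene carbonyl carbon and so places the chain on C3 of the cyclobutenone, while DME ties up ZnCl2 and protects the silyl ether.

Step 5
Reactants: 8 (S)-3-[2-(tert-butyldimethylsilyloxy)tetradecyl]-4,4-dichlorocyclobut-2-en-1-one
Product: 9 (S)-3-[2-(tert-butyldimethylsilyloxy)tetradecyl]cyclobut-2-en-1-one
Conditions: Zn dust, AcOH, TMEDA, EtOH, 0 °C → rt
Reagents that add atoms: none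
Why: Zinc reduction of an α,α-dichloroketone in amine-buffered acetic acid removes both chlorines under conditions mild enough to leave the strained enone and the silyl ether intact.

Step 6
Reactants: 10 acetylene
Product: 13 (triisopropylsilyloxy)acetylene, via lithium acetylide 11 (not isolated), via lithium ethynolate 12 (not isolated)
Conditions: n-BuLi, THF, −78 °C; t-BuOOLi (from t-BuOOH and LiN(SiMe3)2), THF, −78 → −40 °C; i-Pr3SiOTf, −78 → 0 °C; filtration through deactivated silica, used at once
Reagents that add atoms: tert-butyl hydroperoxide (as its lithium salt), CC(C)(C)OO; triisopropylsilyl trifluoromethanesulfonate, CC(C)[Si](OS(=O)(=O)C(F)(F)F)(C(C)C)C(C)C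
Why: Electrophilic oxygenation of a lithium acetylide by lithium tert-butyl peroxide, the acetylide-to-ynolate oxidation used for 1-alkyl siloxyalkynes, followed by O-silylation of the ynolate; the monolithium acetylide is kept cold to prevent disproportionation, and the bulky silyl group favours silylation on oxygen and slows later silyl migration to carbon.

Step 7
Reactants: 9 (S)-3-[2-(tert-butyldimethylsilyloxy)tetradecyl]cyclobut-2-en-1-one; 13 (triisopropylsilyloxy)acetylene
Product: 18 3-[(S)-2-(tert-butyldimethylsilyloxy)tetradecyl]-5-(triisopropylsilyloxy)phenol, via vinylketene 14 (not isolated), via vinylcyclobutenone 15 (not isolated), via dienylketene 16 (not isolated), via cyclohexadienone 17 (not isolated)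
Conditions: 13 (1.5 equiv), toluene, 80 °C then 110 °C, sealed vessel
Reagents that add atoms: none
Why: Danheiser benzannulation: on heating, 9 undergoes reversible four-electron electrocyclic opening to vinylketene 14, which the electron-rich alkyne 13 traps by [2+2] cycloaddition to give 15; this opens again to dienylketene 16, whose thermal six-electron disrotatory electrocyclization forms the third bond and closes the six-membered carbocycle as dienone 17, which tautomerizes to phenol 18. The closest known reaction is the same cascade between 3-alkylcyclobutenones and 1-alkyl-2-siloxyalkynes, and the unsubstituted ynol ether is less hindered at its attacking carbon and should react at least as readily. The selectivity needed is regiochemical and is secured by polarity: the carbon β to oxygen in 13 is the nucleophilic terminus and adds to the ketene carbonyl carbon, so the silyloxy carbon becomes the neighbour of the former C2 of 9 and the ring emerges with OH and OSi(i-Pr)3 meta to each other and the chain meta to both. No stereocenter is formed, and the existing one lies outside the reacting system as a silyl ether that neutral thermal conditions should not disturb. An excess of 13 is used so that the vinylketene is consumed by the alkyne and not by O-acylation of phenol already formed.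

Step 8
Reactants: 18 3-[(S)-2-(tert-butyldimethylsilyloxy)tetradecyl]-5-(triisopropylsilyloxy)phenol
Product: 19 3-[(S)-2-(tert-butyldimethylsilyloxy)tetradecyl]-5-(triisopropylsilyloxy)phenyl acetate
Conditions: Ac2O, pyridine, DMAP (cat.), CH2Cl2, 0 °C → rt
Reagents that add atoms: acetic anhydride, CC(=O)OC(C)=O
Why: DMAP-catalysed acylation of the only free hydroxyl, the phenol that came from the ketene carbonyl, places the acetate on one ring oxygen without any statistical differentiation because the other two oxygens are silylated.

Step 9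
Reactants: 19 3-[(S)-2-(tert-butyldimethylsilyloxy)tetradecyl]-5-(triisopropylsilyloxy)phenyl acetate
Product: 20 3-hydroxy-5-[(S)-2-hydroxytetradecyl]phenyl acetate (target)
Conditions: HF·pyridine, pyridine/THF, 0 °C → rt
Reagents that add atoms: none
Why: Fluoride-mediated desilylation under buffered acidic conditions cleaves both the alkyl TBS ether and the aryl TIPS ether, while the aryl acetate, which basic fluoride could hydrolyse or transfer through a phenoxide, should remain and the stereocenter is not involved.

**Compound list**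
1 | racemic 1,2-epoxytetradecane (2-dodecyloxirane) | CCCCCCCCCCCCC1CO1 | starting material
2 | (S)-1,2-epoxytetradecane | CCCCCCCCCCCC[C@H]1CO1 | intermediate
3 | lithium acetylide–ethylenediamine complex | [Li]C#C.NCCN | starting material
4 | (S)-hexadec-1-yn-4-ol | CCCCCCCCCCCC[C@H](O)CC#C | intermediate
5 | (S)-tert-butyl(hexadec-1-yn-4-yloxy)dimethylsilane | CCCCCCCCCCCC[C@H](O[Si](C)(C)C(C)(C)C)CC#C | intermediate
6 | trichloroacetyl chloride | ClC(=O)C(Cl)(Cl)Cl | starting material
7 | dichloroketene | ClC(Cl)=C=O | intermediate
8 | (S)-3-[2-(tert-butyldimethylsilyloxy)tetradecyl]-4,4-dichlorocyclobut-2-en-1-one | CCCCCCCCCCCC[C@H](O[Si](C)(C)C(C)(C)C)CC1=CC(=O)C1(Cl)Cl | intermediate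
9 | (S)-3-[2-(tert-butyldimethylsilyloxy)tetradecyl]cyclobut-2-en-1-one | CCCCCCCCCCCC[C@H](O[Si](C)(C)C(C)(C)C)CC1=CC(=O)C1 | intermediate
10 | acetylene | C#C | starting material
11 | lithium acetylide | [Li]C#C | intermediate
12 | lithium ethynolate | [Li]OC#C | intermediate
13 | (triisopropylsilyloxy)acetylene | C#CO[Si](C(C)C)(C(C)C)C(C)C | intermediate
14 | (S)-5-(tert-butyldimethylsilyloxy)-3-methylideneheptadec-1-en-1-one (vinylketene) | CCCCCCCCCCCC[C@H](O[Si](C)(C)C(C)(C)C)CC(=C)C=C=O | intermediate
15 | 4-[(4S)-4-(tert-butyldimethylsilyloxy)hexadec-1-en-2-yl]-3-(triisopropylsilyloxy)cyclobut-2-en-1-one (both epimers at ring C4) | CCCCCCCCCCCC[C@H](O[Si](C)(C)C(C)(C)C)CC(=C)C1C(=O)C=C1O[Si](C(C)C)(C(C)C)C(C)C | intermediate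
16 | (7S)-7-(tert-butyldimethylsilyloxy)-5-methylidene-3-(triisopropylsilyloxy)nonadeca-1,3-dien-1-one (dienylketene, ketene and alkenyl groups cis on C3=C4) | CCCCCCCCCCCC[C@H](O[Si](C)(C)C(C)(C)C)CC(=C)/C=C(O[Si](C(C)C)(C(C)C)C(C)C)\C=C=O | intermediate
17 | 5-[(S)-2-(tert-butyldimethylsilyloxy)tetradecyl]-3-(triisopropylsilyloxy)cyclohexa-2,4-dien-1-one | CCCCCCCCCCCC[C@H](O[Si](C)(C)C(C)(C)C)CC1=CC(O[Si](C(C)C)(C(C)C)C(C)C)=CC(=O)C1 | intermediate
18 | 3-[(S)-2-(tert-butyldimethylsilyloxy)tetradecyl]-5-(triisopropylsilyloxy)phenol | CCCCCCCCCCCC[C@H](O[Si](C)(C)C(C)(C)C)Cc1cc(O)cc(O[Si](C(C)C)(C(C)C)C(C)C)c1 | intermediate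
19 | 3-[(S)-2-(tert-butyldimethylsilyloxy)tetradecyl]-5-(triisopropylsilyloxy)phenyl acetate | CCCCCCCCCCCC[C@H](O[Si](C)(C)C(C)(C)C)Cc1cc(OC(C)=O)cc(O[Si](C(C)C)(C(C)C)C(C)C)c1 | intermediate
20 | 3-hydroxy-5-[(S)-2-hydroxytetradecyl]phenyl acetate | CCCCCCCCCCCC[C@H](O)Cc1cc(O)cc(OC(C)=O)c1 | target

**Step count**
Total steps: 9. Longest linear sequence: 8 (steps 1–5, 7, 8, 9); step 6 is a one-step branch.

**Steps most likely to fail**

Step 6. Process at risk: monolithium acetylide may disproportionate to insoluble dilithium acetylide before oxygen transfer, and the parent ynolate may be silylated on carbon or the ynol ether may rearrange to a silylketene during isolation. The fallback sets out from 9 and returns at 19; it blocks the free alkyne carbon with silicon, which makes the acetylide stable, and removes that silicon from the arene later. Commercial ethynyltrimethylsilane is lithiated with n-BuLi to lithium (trimethylsilyl)acetylide F1. This is oxidised with t-BuOOLi to lithium (trimethylsilyl)ethynolate F2 and O-silylated with i-Pr3SiOTf to trimethyl{[tri(propan-2-yl)silyl]oxyethynyl}silane F3. Heating F3 with 9 in toluene should give, with the same regiochemistry, 5-[(S)-2-(tert-butyldimethylsilyloxy)tetradecyl]-3-(triisopropylsilyloxy)-2-(trimethylsilyl)phenol F4. Acetylation (Ac2O, pyridine, DMAP) gives 5-[(S)-2-(tert-butyldimethylsilyloxy)tetradecyl]-3-(triisopropylsilyloxy)-2-(trimethylsilyl)phenyl acetate F5. Ipso-protodesilylation of this electron-rich arylsilane with CF3CO2H in CH2Cl2 at 0 °C then gives 19.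

Step 7. Process at risk: thermal oxygen-to-carbon silyl shift or oligomerization of the unsubstituted ynol ether may outrun its capture by the vinylketene, and the vinylketene may acylate the phenol already formed. The fallback sets out from 2 and returns at 20; it abandons ring construction and attaches a preformed arene to the epoxide. Commercial 1,3-bis(benzyloxy)-5-bromobenzene and Mg in THF give 3,5-bis(benzyloxy)phenylmagnesium bromide F6. With CuI (10 mol %) at −30 → 0 °C this opens 2 at the terminal carbon to (S)-1-[3,5-bis(benzyloxy)phenyl]tetradecan-2-ol F7. Silylation (TBSCl, imidazole, DMF) gives {[(S)-1-[3,5-bis(benzyloxy)phenyl]tetradecan-2-yl]oxy}(tert-butyl)dimethylsilane F8, and hydrogenolysis (H2, Pd/C, EtOAc) gives 5-[(S)-2-(tert-butyldimethylsilyloxy)tetradecyl]benzene-1,3-diol F9. Monoacetylation of the two equivalent phenols (Ac2O, 1 equiv, pyridine, CH2Cl2, 0 °C; statistical, with diol and diacetate recycled through K2CO3/MeOH) gives 3-[(S)-2-(tert-butyldimethylsilyloxy)tetradecyl]-5-hydroxyphenyl acetate F10. HF·pyridine then gives 20.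

Step 4. Process at risk: Lewis-acidic ZnCl2 may erode the silyl ether, and dichloroketene may oligomerize faster than it adds to an unactivated terminal alkyne. The fallback sets out from 5 and returns at 9, bypassing 8; it replaces the ketene by a keteniminium ion and needs no dechlorination. N,N-Dimethylacetamide, Tf2O and 2,4,6-collidine in refluxing 1,2-dichloroethane generate the keteniminium triflate, which should add to 5 with the same regiochemistry. The adduct is N-{(S)-3-[2-(tert-butyldimethylsilyloxy)tetradecyl]cyclobut-2-en-1-ylidene}-N-methylmethanaminium trifluoromethanesulfonate F11, and hydrolysis with aqueous NaHCO3 gives 9.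

**Further compounds**
F1 | step 6 | lithium (trimethylsilyl)acetylide | C[Si](C)(C)C#C[Li]
F2 | step 6 | lithium (trimethylsilyl)ethynolate | C[Si](C)(C)C#CO[Li]
F3 | step 6 | trimethyl{[tri(propan-2-yl)silyl]oxyethynyl}silane | C[Si](C)(C)C#CO[Si](C(C)C)(C(C)C)C(C)C
F4 | step 6 | 5-[(S)-2-(tert-butyldimethylsilyloxy)tetradecyl]-3-(triisopropylsilyloxy)-2-(trimethylsilyl)phenol | CCCCCCCCCCCC[C@H](O[Si](C)(C)C(C)(C)C)Cc1cc(O)c([Si](C)(C)C)c(O[Si](C(C)C)(C(C)C)C(C)C)c1
F5 | step 6 | 5-[(S)-2-(tert-butyldimethylsilyloxy)tetradecyl]-3-(triisopropylsilyloxy)-2-(trimethylsilyl)phenyl acetate | CCCCCCCCCCCC[C@H](O[Si](C)(C)C(C)(C)C)Cc1cc(OC(C)=O)c([Si](C)(C)C)c(O[Si](C(C)C)(C(C)C)C(C)C)c1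
F6 | step 7 | 3,5-bis(benzyloxy)phenylmagnesium bromide | Br[Mg]c1cc(OCc2ccccc2)cc(OCc2ccccc2)c1
F7 | step 7 | (S)-1-[3,5-bis(benzyloxy)phenyl]tetradecan-2-ol | CCCCCCCCCCCC[C@H](O)Cc1cc(OCc2ccccc2)cc(OCc2ccccc2)c1
F8 | step 7 | {[(S)-1-[3,5-bis(benzyloxy)phenyl]tetradecan-2-yl]oxy}(tert-butyl)dimethylsilane | CCCCCCCCCCCC[C@H](O[Si](C)(C)C(C)(C)C)Cc1cc(OCc2ccccc2)cc(OCc2ccccc2)c1
F9 | step 7 | 5-[(S)-2-(tert-butyldimethylsilyloxy)tetradecyl]benzene-1,3-diol | CCCCCCCCCCCC[C@H](O[Si](C)(C)C(C)(C)C)Cc1cc(O)cc(O)c1
F10 | step 7 | 3-[(S)-2-(tert-butyldimethylsilyloxy)tetradecyl]-5-hydroxyphenyl acetate | CCCCCCCCCCCC[C@H](O[Si](C)(C)C(C)(C)C)Cc1cc(O)cc(OC(C)=O)c1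
F11 | step 4 | N-{(S)-3-[2-(tert-butyldimethylsilyloxy)tetradecyl]cyclobut-2-en-1-ylidene}-N-methylmethanaminium trifluoromethanesulfonate | CCCCCCCCCCCC[C@H](O[Si](C)(C)C(C)(C)C)CC1=CC(=[N+](C)C)C1.[O-]S(=O)(=O)C(F)(F)F
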